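The earlier runs and the new flask are simulated with constants of no real substance, noise included.

The amber run gains X at 0.0653 min⁻¹, as a fraction of the D charged, on average over its first 1.50 min. Between the next readings the rate is 0.0116 min⁻¹, slower by a factor of 5.63. It then drops to 0.00175 min⁻¹, slower by a further factor of 6.63, so the slowing read from these readings accumulates to a factor of 37.3.

| setting | amber | north | south-east | south | east |
|---|---|---|---|---|---|
| D | 0.75 M | 0.75 M | 0.75 M | 0.75 M | 0.75 M |
| E | 1.1 equiv | 1.10 equiv | 1.10 equiv | 1.10 equiv | 1.10 equiv |
| G | 1 equiv | 1.00 equiv | 1.00 equiv | 1.00 equiv | 1.00 equiv |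
| Q | 0.05 mol% | 0.1 mol% | 0.1 mol% | 0.1 mol% | 0.1 mol% |
| Z | 0.83 mM | 0.83 mM | 0.83 mM | 0.83 mM | 0.83 mM |
| temperature | 85 °C | 85 °C | 110 °C | 60 °C | 35 °C |
| remark | run made earlier |  |  |  |  |
| time |  | 2.0 h | 2.0 h | 2.0 h | 2.0 h |

- amber (time / min: X / %): 1.50: 9.8; 4.00: 12.7; 8.00: 13.4; 12.0: 12.4

(each reading ± 0.5 percentage points)

- the earlier runs do not show what temperature does; that part of a forecast is a guess
- no earlier run changes the charge of Q; that part of a forecast is a guess

* which flask leads in amount of X, in percent of the D charged ("all alike" within 1.5 percentage points) (north / south-east / south / east / all alike)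
* how much X is there at the end, in percent of the D charged: north
* how much X is there at the end, in percent of the D charged: south-east
* how much X is there at the end, in percent of the D charged: south
* how much X is there at the end, in percent of the D charged: east

In the last interval the rate read from the amber run changes sign: X falls by 0.00250 min⁻¹. The amber run therefore appears to lose X. The drop of 1 percentage point stands against a scatter of 0.5 points per reading, so what follows is a rough reading. Dividing the peak reading by this loss rate gives the drain time t_d = 53.6 min, the time in which the late loss, held steady, would empty the amber run of X.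

If the clock runs with the loading, which is a guess because no earlier run changes Q, then north at twice the amber loading drains in 26.8 min. Its 2.0 h then spans n = 4.48 drain times, so this reckoning puts north below the amber peak reading of 13.4%, not above it. Temperature lies outside these readings. As a guess, a colder flask drains more slowly, which points to east if 2.0 h lets it climb.

The forecast reads the stall as “catalyst death rather than equilibrium or substrate depletion”. It gives 23% in north, 13% in south-east, 35% in south and 26% in east, with south leading. The two part on north: the forecast keeps a plateau there, and the reckoning above drains it.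

The flasks give 2.46% in north, 0.762% in south-east, 14.3% in south and 33.8% in east, so east leads.

    D + E + Q ⇌ Q + X (K = 1.00 M⁻¹, k = 2.00 M⁻² s⁻¹, Ea = 47.0 kJ mol⁻¹, ΔH = −47.0 kJ mol⁻¹)
    G + E + Q → Q + J (k = 1.80 M⁻² s⁻¹, Ea = 42.0 kJ mol⁻¹)
    Q + Z ⇌ L (K = 1800 M⁻¹, k = 4.10 M⁻¹ s⁻¹, Ea = 40.0 kJ mol⁻¹, ΔH = −47.0 kJ mol⁻¹)
    (constants at 60 °C)

North, at n = 4.48, holds 3.52% of X after 1.00 h and 2.46% after 2.00 h, so X is still falling there. In south-east the back reaction of X to D, E and Q is the main reason for the low reading: with it taken away, that flask reads 61.1% instead of 0.762%. The amber run carried on to 2.0 h at its own loading lies 2.24 drain times out and reads 3.59%.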